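In this flask the target cannot pass 60.0 % of the substrate charged, since each turn of step 1 takes one coupling partner, the limiting reagent, and 0.600 equiv was charged.

    substrate + coupling partner → target (k1 = 0.065 L mol⁻¹ s⁻¹)
    substrate + 2 coupling partner → side product (k2 = 0.018 L² mol⁻² s⁻¹)
    coupling partner → decomposed reagent (k3 = 0.0045 s⁻¹)
    2 coupling partner → homo dimer (k4 = 0.013 L mol⁻¹ s⁻¹)

substrate 0.10 M; coupling partner 0.600 equiv; time 5.0 h

- a doubled species enters its step squared and goes two at a time
- the reaction counts as stopped when no species that holds the substrate changes by six tenths of a point or more over the second half of the time
- run time (flask): 5.0 h

- why nothing more happens at 5.0 h, or that something still does (all of the substrate has reacted / the coupling partner has run out first / it is still moving)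
- share of the substrate used up at 5.0 h
- target at 5.0 h, in percent of the substrate charged

Each coupling partner faces two rates: capture by substrate, at first 0.390 min⁻¹, and decay, 0.270 min⁻¹. Their quotient contains no clock, so my reckoning carries the tie point, 0.692: the fraction of the substrate charge at which capture and decay run equal. Counting these two rates, capture's share at any fraction of substrate left is that fraction over itself plus the tie point.

I set the other steps aside. Step 1 uses substrate 60 times faster than step 2 at the start, and dimerisation begins at 0.347 of decay, fading with the partner, so the reckoning should run somewhat high.

The starting share gives 35.5 % conversion, so the mean fraction of substrate is 0.823, and its share gives 32.6 %. Decay's half-life of 2.6 min is far shorter than 5.0 h, so the partner should be shared out early.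

The forecast says the coupling partner has run out first, with 30.6 % conversion, lower than my figure, and 30.3 % target, on the ground of “about half of it reaching the substrate”.

The simulation gives the coupling partner has run out first, 30.6 % and 30.3 %, with 0 % of the partner left at 5.00 h, so the forecast stands. Its conversion would be 5 points out at 0.488 equiv or 0.720 equiv of coupling partner. The wearing away of coupling partner is the main reason substrate remains in this flask: with it taken away, conversion rises from 30.6 % to 100 %. Decay is a part of that reason: with the path to decomposed reagent struck out, conversion reaches 52.2 %, 31 % of what is missing.

In the neighbour with 0.40 M of substrate, the equivalents held, the tie point falls to 0.173, and the same two passes give 48.7 %. That flask gives 43.3 %.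

(All constants were drawn at random within sensible limits, and the outcome is calculated.)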